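**Plan**
- Retrosynthesis: the pyran ring of the 2H-chromene is contracted by cutting C4–C4a and returning C4 to C8a, which gives a 1-oxaspiro[4.5]deca-3,6,9-trien-8-one. Cutting its O1–C8a bond gives a para-(Z)-alkenylphenol; further cuts are aryl–C4 (Sonogashira), C7'=C8' (Still–Gennari) and the alkyne (from a 2,3-epoxy chloride of farnesol).
- Enabling feature: O1 sits on C8a, which is para to the C6 hydroxyl and has only one hydrogen-bearing neighbour (C4a; C8 carries the methyl). A phenol can therefore be oxidized at this para carbon to a spiro 2,5-dihydrofuran (O1, C2, C3, C4, C8a) dienone, and a 1,2-shift of the alkenyl carbon C4 from C8a to C4a enlarges this five-membered ring to the pyran ring while the arene is restored.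
- Forward: farnesol → terminal oxirane → asymmetric 2,3-epoxidation → epoxy chloride → tertiary alkynol → aldehyde → (Z)-enoate → arylalkyne → (Z)-alkene → spiro dienone (five-membered oxygen ring) → ring expansion to the chromenol → acid.
- Stereochemistry: C2 (R) is set by the Sharpless epoxidation with D-(−)-diethyl tartrate, and none of its four bonds is broken afterwards. The 3'E alkene comes from farnesol, the 7'Z alkene from the Still–Gennari olefination.

Key step: step 11

Remark: target atom numbers are used for the chromene (O1, C2, C3, C4, C4a, C5–C8, C8a) and primed numbers for the side chain. (2E,6E)-Farnesol of high isomeric purity is assumed, and the enantiomeric purity reached in step 2 is assumed to be carried to the target because no later step breaks a bond at that carbon.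

**Route**

Step 1
Reactants: 1 (2E,6E)-farnesol
Product: 3 (2E,6E)-10,11-epoxyfarnesol (racemic at the oxirane CH), via terminal bromohydrin 2 (not isolated)
Conditions: NBS, THF/H2O, 0 °C; then K2CO3, MeOH, rt
Reagents that add atoms: water, O (oxirane oxygen); N-bromosuccinimide, O=C1CCC(=O)N1Br (bromine of intermediate 2 only)
Why: Terminal-selective bromohydrin formation of a coiled polyene in aqueous THF (the 2,3-alkene is deactivated by the allylic oxygen), water opening the bromonium ion at the tertiary carbon and carbonate closing the oxirane; the new oxirane carbon forms as both epimers, which is irrelevant because it is excised in step 5.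

Step 2
Reactants: 3 (2E,6E)-10,11-epoxyfarnesol
Product: 4 [(2R,3R)-3-[(3E)-6-(3,3-dimethyloxiran-2-yl)-4-methylhex-3-en-1-yl]-3-methyloxiran-2-yl]methanol
Conditions: Ti(OiPr)4 (cat.), D-(−)-diethyl tartrate (cat.), t-BuOOH, 4 Å molecular sieves, CH2Cl2, −20 °C
Reagents that add atoms: tert-butyl hydroperoxide, CC(C)(C)OO
Why: Sharpless asymmetric epoxidation acts only on the allylic alcohol alkene, and the titanium D-(−)-tartrate catalyst delivers oxygen to the face that should give the (2R,3R)-epoxy alcohol (reagent control), which fixes the future C2 of the chromene.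

Step 3
Reactants: 4 (2R,3R)-diepoxy alcohol
Product: 5 (2S,3R)-2-(chloromethyl)-3-[(3E)-6-(3,3-dimethyloxiran-2-yl)-4-methylhex-3-en-1-yl]-3-methyloxirane
Conditions: PPh3, CCl4, NaHCO3 (cat.), reflux
Reagents that add atoms: tetrachloromethane, ClC(Cl)(Cl)Cl
Why: Appel chlorination of the primary alcohol under buffered neutral conditions leaves both oxiranes intact and touches no stereocentre (the descriptor at C2 changes to S only through the CIP priority of CH2Cl).

Step 4
Reactants: 5 (2S,3R)-epoxy chloride
Product: 7 (3R,6E)-9-(3,3-dimethyloxiran-2-yl)-3,7-dimethylnon-6-en-1-yn-3-ol, via chlorovinyl alkoxide 6 (not isolated)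
Conditions: n-BuLi (3.2 equiv), THF, −78 °C; then H2O
Reagents that add atoms: none
Why: Base-induced double elimination of a 2,3-epoxy chloride (deprotonation at CH2Cl opens the oxirane to the chlorovinyl alkoxide, and a second dehydrochlorination gives the alkyne); the tertiary C–O bond is retained, so the carbinol should keep its configuration (R), and the unactivated trisubstituted oxirane should survive at −78 °C.

Step 5
Reactants: 7 (3R,6E)-alkynol oxirane
Product: 8 (4E,8R)-8-hydroxy-4,8-dimethyldec-4-en-9-ynal
Conditions: H5IO6, THF/Et2O, 0 °C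
Reagents that add atoms: none
Why: Periodic acid hydrolyses the trisubstituted oxirane to the glycol and cleaves it in the same flask with loss of acetone (both oxirane epimers converge), while the alkyne, the tertiary alcohol and the remaining alkene are inert.

Step 6
Reactants: 9 methyl bis(2,2,2-trifluoroethyl)phosphonoacetate; 10 5-bromo-2-methylpent-2-ene
Product: 11 methyl 2-[bis(2,2,2-trifluoroethoxy)phosphoryl]-6-methylhept-5-enoate (racemic)
Conditions: NaH, NaI (cat.), DMSO, rt → 50 °C
Reagents that add atoms: none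
Why: C-alkylation of the stabilized phosphonoacetate anion with a primary bromide under iodide catalysis; the new α-stereocentre is formed as a racemate and disappears in step 7.

Step 7
Reactants: 8 (4E,8R)-8-hydroxy-4,8-dimethyldec-4-en-9-ynal; 11 α-homoprenyl phosphonate
Product: 12 methyl (2Z,6E,10R)-10-hydroxy-6,10-dimethyl-2-(4-methylpent-3-en-1-yl)dodeca-2,6-dien-11-ynoate
Conditions: 11 (1.2 equiv), KN(SiMe3)2 (1.15 equiv), 18-crown-6, THF, −78 °C; then 8
Reagents that add atoms: none
Why: Still–Gennari variant of the Horner–Wadsworth–Emmons olefination, in which the electron-poor bis(trifluoroethyl) phosphonate with a dissociated potassium counter-ion eliminates from the kinetic adduct and should give the (Z)-trisubstituted enoate (ester cis to the new chain); only the stabilized anion is present, so the alkyne C–H and the tertiary hydroxyl are not deprotonated.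

Step 8
Reactants: 12 (Z)-enoate alkynol; 13 4-iodo-3-methylphenol
Product: 14 methyl (2Z,6E,10R)-10-hydroxy-12-(4-hydroxy-2-methylphenyl)-6,10-dimethyl-2-(4-methylpent-3-en-1-yl)dodeca-2,6-dien-11-ynoate
Conditions: PdCl2(PPh3)2 (3 mol %), CuI (6 mol %), Et3N, THF (degassed), 40 °C
Reagents that add atoms: none
Why: Sonogashira coupling (oxidative addition of the aryl iodide to zerovalent palladium formed in the flask, transmetalation from the copper acetylide, reductive elimination), which tolerates the free phenol, the tertiary propargylic alcohol and the enoate.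

Step 9
Reactants: 14 arylalkyne
Product: 15 methyl (2Z,6E,10R,11Z)-10-hydroxy-12-(4-hydroxy-2-methylphenyl)-6,10-dimethyl-2-(4-methylpent-3-en-1-yl)dodeca-2,6,11-trienoate
Conditions: H2 (1 atm), Pd on CaCO3 poisoned with Pb(OAc)2 (Lindlar catalyst), quinoline, EtOAc, rt
Reagents that add atoms: none
Why: Lindlar semihydrogenation adds hydrogen syn on the poisoned surface and should give the (Z)-alkene that places the tertiary hydroxyl next to the arene, while the trisubstituted alkenes are not reduced.

Step 10
Reactants: 15 para-(Z)-alkenylphenol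
Product: 16 methyl (2Z,6E)-9-[(2R)-2,6-dimethyl-8-oxo-1-oxaspiro[4.5]deca-3,6,9-trien-2-yl]-6-methyl-2-(4-methylpent-3-en-1-yl)nona-2,6-dienoate (both epimers at the spiro carbon)
Conditions: PhI(OAc)2 (1.05 equiv), NaHCO3, MeCN, −10 → 0 °C
Reagents that add atoms: none
Why: Oxidative dearomatization of a para-substituted phenol with trivalent iodine (ligand exchange at iodine, loss of PhI, capture of the aryloxenium-type intermediate at the para carbon by the cis-held tertiary hydroxyl in a 5-exo closure) forms the aryl C–O bond without touching the C2–O bond, and the spiro stereocentre forms as both epimers, which is of no consequence because it becomes aromatic in step 11.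

Step 11
Reactants: 16 spiro trienone
Product: 17 methyl (2Z,6E)-9-[(2R)-6-hydroxy-2,8-dimethyl-2H-chromen-2-yl]-6-methyl-2-(4-methylpent-3-en-1-yl)nona-2,6-dienoate
Conditions: BF3·OEt2 (20 mol %), CH2Cl2, −40 → 0 °C; aq. NaHCO3
Reagents that add atoms: none
Why: Proposed new method: BF3 binds the dienone carbonyl of 16 and generates a hydroxypentadienyl-type cation with positive charge on the two carbons that flank the spiro carbon; the alkenyl carbon C4 of the 2,5-dihydrofuran then shifts with its electron pair from the spiro carbon (future C8a) to the hydrogen-bearing neighbour (future C4a), the charge passes to the spiro carbon where O1 stabilizes it as an oxocarbenium ion, and loss of the proton from C4a restores the arene as the 6-hydroxy-2H-chromene. The closest known reaction type is the acid-promoted dienone–phenol rearrangement of 4,4-disubstituted cyclohexa-2,5-dienones, in particular the ring enlargement of spiro[4.5]decadienones to fused phenols and the quinol variant in which carbon and not oxygen migrates; a 1,2-alkenyl shift inside a 1-oxaspiro[4.5]deca-3,6,9-trien-8-one that delivers a 2H-chromen-6-ol is the extension proposed here. No ring is closed by cyclization: the six-membered pyran ring arises from the five-membered ring (O1, C2, C3, C4, spiro carbon) by a suprafacial 1,2-shift of the Wagner–Meerwein type that inserts C4a between C4 and C8a, the cis alkene being fixed by the ring. No stereocentre is formed; the spiro centre is destroyed, so both epimers of 16 converge, and C2 keeps the R configuration because none of its four bonds takes part. The step needs migration of carbon and not oxygen (carbon migration leaves an oxygen-stabilized cation, and an alkenyl group has a high migratory aptitude), migration toward the CH position and not toward the methyl-bearing carbon (only the former can be completed by proton loss, the latter is more hindered and reversible), and survival of the tertiary allylic C2–O1 bond (the Lewis acid sits on the carbonyl oxygen, the cationic ring makes O1 a poor leaving group, and low temperature with a catalytic amount of acid is used).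

Step 12
Reactants: 17 (R)-sargachromenol methyl ester
Product: 18 (R)-sargachromenol
Conditions: LiOH·H2O, THF/MeOH/H2O (degassed, argon), 40 °C; then cold 0.5 M HCl to pH 4
Reagents that add atoms: lithium hydroxide, [Li+].[OH-]
Why: Saponification by acyl–oxygen cleavage involves neither the stereocentre nor an alkene, and exclusion of air protects the electron-rich chromenol phenoxide.

**Compound list**
1 | (2E,6E)-farnesol, (2E,6E)-3,7,11-trimethyldodeca-2,6,10-trien-1-ol | CC(C)=CCC/C(C)=C/CC/C(C)=C/CO | starting material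
2 | (2E,6E)-10-bromo-3,7,11-trimethyldodeca-2,6-diene-1,11-diol (racemic at C10; not isolated) | CC(C)(O)C(Br)CC/C(C)=C/CC/C(C)=C/CO | intermediate
3 | (2E,6E)-9-(3,3-dimethyloxiran-2-yl)-3,7-dimethylnona-2,6-dien-1-ol (10,11-epoxyfarnesol, racemic at the oxirane CH) | CC1(C)OC1CC/C(C)=C/CC/C(C)=C/CO | intermediate
4 | [(2R,3R)-3-[(3E)-6-(3,3-dimethyloxiran-2-yl)-4-methylhex-3-en-1-yl]-3-methyloxiran-2-yl]methanol (both epimers at the remote oxirane CH) | CC1(C)OC1CC/C(C)=C/CC[C@@]1(C)O[C@@H]1CO | intermediate
5 | (2S,3R)-2-(chloromethyl)-3-[(3E)-6-(3,3-dimethyloxiran-2-yl)-4-methylhex-3-en-1-yl]-3-methyloxirane | CC1(C)OC1CC/C(C)=C/CC[C@@]1(C)O[C@@H]1CCl | intermediate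
6 | lithium (3R,6E)-1-chloro-9-(3,3-dimethyloxiran-2-yl)-3,7-dimethylnona-1,6-dien-3-olate (geometry of the chloroalkene not assigned; not isolated) | CC1(C)OC1CC/C(C)=C/CC[C@@](C)([O-])C=CCl.[Li+] | intermediate
7 | (3R,6E)-9-(3,3-dimethyloxiran-2-yl)-3,7-dimethylnon-6-en-1-yn-3-ol | CC1(C)OC1CC/C(C)=C/CC[C@@](C)(O)C#C | intermediate
8 | (4E,8R)-8-hydroxy-4,8-dimethyldec-4-en-9-ynal | O=CCC/C(C)=C/CC[C@@](C)(O)C#C | intermediate
9 | methyl bis(2,2,2-trifluoroethyl)phosphonoacetate | COC(=O)CP(=O)(OCC(F)(F)F)OCC(F)(F)F | starting material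
10 | 5-bromo-2-methylpent-2-ene | CC(C)=CCCBr | starting material
11 | methyl 2-[bis(2,2,2-trifluoroethoxy)phosphoryl]-6-methylhept-5-enoate (racemic) | COC(=O)C(CCC=C(C)C)P(=O)(OCC(F)(F)F)OCC(F)(F)F | intermediate
12 | methyl (2Z,6E,10R)-10-hydroxy-6,10-dimethyl-2-(4-methylpent-3-en-1-yl)dodeca-2,6-dien-11-ynoate | CC(C)=CCC/C(=C/CC/C(C)=C/CC[C@@](C)(O)C#C)C(=O)OC | intermediate
13 | 4-iodo-3-methylphenol | Cc1cc(O)ccc1I | starting material
14 | methyl (2Z,6E,10R)-10-hydroxy-12-(4-hydroxy-2-methylphenyl)-6,10-dimethyl-2-(4-methylpent-3-en-1-yl)dodeca-2,6-dien-11-ynoate | CC(C)=CCC/C(=C/CC/C(C)=C/CC[C@@](C)(O)C#Cc1ccc(O)cc1C)C(=O)OC | intermediate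
15 | methyl (2Z,6E,10R,11Z)-10-hydroxy-12-(4-hydroxy-2-methylphenyl)-6,10-dimethyl-2-(4-methylpent-3-en-1-yl)dodeca-2,6,11-trienoate | CC(C)=CCC/C(=C/CC/C(C)=C/CC[C@@](C)(O)/C=C\c1ccc(O)cc1C)C(=O)OC | intermediate
16 | methyl (2Z,6E)-9-[(2R)-2,6-dimethyl-8-oxo-1-oxaspiro[4.5]deca-3,6,9-trien-2-yl]-6-methyl-2-(4-methylpent-3-en-1-yl)nona-2,6-dienoate (both epimers at the spiro carbon) | CC(C)=CCC/C(=C/CC/C(C)=C/CC[C@]1(C)C=CC2(O1)C=CC(=O)C=C2C)C(=O)OC | intermediate
17 | methyl (2Z,6E)-9-[(2R)-6-hydroxy-2,8-dimethyl-2H-chromen-2-yl]-6-methyl-2-(4-methylpent-3-en-1-yl)nona-2,6-dienoate | CC(C)=CCC/C(=C/CC/C(C)=C/CC[C@]1(C)C=Cc2cc(O)cc(C)c2O1)C(=O)OC | intermediate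
18 | (R)-sargachromenol, (2Z,6E)-9-[(2R)-6-hydroxy-2,8-dimethyl-2H-chromen-2-yl]-6-methyl-2-(4-methylpent-3-en-1-yl)nona-2,6-dienoic acid | CC(C)=CCC/C(=C/CC/C(C)=C/CC[C@]1(C)C=Cc2cc(O)cc(C)c2O1)C(=O)O | target

**Step count and risks**

Total step count: 12. Longest linear sequence: 11 steps (steps 1–5 and 7–12, from farnesol).

The three steps most likely to fail:

1. Step 11 (Proposed new method). The Lewis acid may cause heterolysis of the tertiary allylic C2–O1 bond, with loss of configuration or elimination. Alternatively, the shift may go toward the methyl-bearing carbon and be followed by a methyl shift to a skeletal isomer, faster than the productive path.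
 Fallback (known chemistry, sets out from 15 and returns at 18): the double bond is introduced after the ring enlargement. The (Z)-disubstituted styrenyl alkene of 15 is reduced with diimide (2-nitrobenzenesulfonyl hydrazide, Et3N, CH2Cl2, rt), which should spare the trisubstituted alkenes, to give methyl (2Z,6E,10R)-10-hydroxy-12-(4-hydroxy-2-methylphenyl)-6,10-dimethyl-2-(4-methylpent-3-en-1-yl)dodeca-2,6-dienoate F1. PhI(OAc)2 in MeCN then gives the saturated spiro ether dienone methyl (2Z,6E)-9-[(2R)-2,6-dimethyl-8-oxo-1-oxaspiro[4.5]deca-6,9-dien-2-yl]-6-methyl-2-(4-methylpent-3-en-1-yl)nona-2,6-dienoate F2. F2 has no allylic ether and should undergo the classical acid-promoted dienone–phenol (quinol ether) rearrangement with migration of the sp3 carbon to give the chroman-6-ol methyl (2Z,6E)-9-[(2R)-6-hydroxy-2,8-dimethyl-3,4-dihydro-2H-chromen-2-yl]-6-methyl-2-(4-methylpent-3-en-1-yl)nona-2,6-dienoate F3. Acetylation (Ac2O, pyridine) gives the 6-O-acetyl chroman ester F4, DDQ in hot benzene dehydrogenates C3–C4 to the 6-O-acetyl 2H-chromene ester F5, and LiOH cleaves acetate and methyl ester together to reach 18.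

2. Step 10. The delocalized aryloxenium intermediate of a para-alkenylphenol may be intercepted by acetate or by a chain alkene, or the polyene may be attacked by the trivalent iodine reagent, before the hindered tertiary hydroxyl closes the five-membered ring.
 Fallback (sets out from 8 and returns at 17): the oxidation is moved to a substrate with one isolated alkene and no ester, and the enoate is attached last. Sonogashira coupling of 8 with 13 gives (4E,8R)-8-hydroxy-10-(4-hydroxy-2-methylphenyl)-4,8-dimethyldec-4-en-9-ynal F6. Lindlar semihydrogenation gives (4E,8R,9Z)-8-hydroxy-10-(4-hydroxy-2-methylphenyl)-4,8-dimethyldeca-4,9-dienal F7. PhI(OAc)2 gives the spiro trienone aldehyde (4E)-7-[(2R)-2,6-dimethyl-8-oxo-1-oxaspiro[4.5]deca-3,6,9-trien-2-yl]-4-methylhept-4-enal F8. The BF3-catalysed ring expansion gives the chromenol aldehyde (4E)-7-[(2R)-6-hydroxy-2,8-dimethyl-2H-chromen-2-yl]-4-methylhept-4-enal F9. Still–Gennari olefination of F9 with the potassium salt of 11 (one further equivalent of base for the phenol) returns to 17.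

3. Step 12. Saponification of the α-branched (Z)-enoate may be slow, which would allow Z to E isomerization through reversible conjugate addition of hydroxide and air oxidation of the chromenol phenoxide during prolonged exposure to base.
 Fallback (sets out from 15 and returns at 18): the ester is cleaved before the sensitive ring system exists. LiOH hydrolysis of 15, which carries neither a dienone nor a chromenol and allows removal of any geometric isomer, gives (2Z,6E,10R,11Z)-10-hydroxy-12-(4-hydroxy-2-methylphenyl)-6,10-dimethyl-2-(4-methylpent-3-en-1-yl)dodeca-2,6,11-trienoic acid F10. PhI(OAc)2 gives the spiro trienone acid (2Z,6E)-9-[(2R)-2,6-dimethyl-8-oxo-1-oxaspiro[4.5]deca-3,6,9-trien-2-yl]-6-methyl-2-(4-methylpent-3-en-1-yl)nona-2,6-dienoic acid F11. The BF3-promoted ring expansion of F11 then delivers 18 directly as the last step.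

**Further compounds**
F1 | step 11 | methyl (2Z,6E,10R)-10-hydroxy-12-(4-hydroxy-2-methylphenyl)-6,10-dimethyl-2-(4-methylpent-3-en-1-yl)dodeca-2,6-dienoate | CC(C)=CCC/C(=C/CC/C(C)=C/CC[C@@](C)(O)CCc1ccc(O)cc1C)C(=O)OC
F2 | step 11 | methyl (2Z,6E)-9-[(2R)-2,6-dimethyl-8-oxo-1-oxaspiro[4.5]deca-6,9-dien-2-yl]-6-methyl-2-(4-methylpent-3-en-1-yl)nona-2,6-dienoate | CC(C)=CCC/C(=C/CC/C(C)=C/CC[C@]1(C)CCC2(O1)C=CC(=O)C=C2C)C(=O)OC
F3 | step 11 | methyl (2Z,6E)-9-[(2R)-6-hydroxy-2,8-dimethyl-3,4-dihydro-2H-chromen-2-yl]-6-methyl-2-(4-methylpent-3-en-1-yl)nona-2,6-dienoate | CC(C)=CCC/C(=C/CC/C(C)=C/CC[C@]1(C)CCc2cc(O)cc(C)c2O1)C(=O)OC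
F4 | step 11 | methyl (2Z,6E)-9-[(2R)-6-(acetyloxy)-2,8-dimethyl-3,4-dihydro-2H-chromen-2-yl]-6-methyl-2-(4-methylpent-3-en-1-yl)nona-2,6-dienoate | CC(C)=CCC/C(=C/CC/C(C)=C/CC[C@]1(C)CCc2cc(OC(C)=O)cc(C)c2O1)C(=O)OC
F5 | step 11 | methyl (2Z,6E)-9-[(2R)-6-(acetyloxy)-2,8-dimethyl-2H-chromen-2-yl]-6-methyl-2-(4-methylpent-3-en-1-yl)nona-2,6-dienoate | CC(C)=CCC/C(=C/CC/C(C)=C/CC[C@]1(C)C=Cc2cc(OC(C)=O)cc(C)c2O1)C(=O)OC
F6 | step 10 | (4E,8R)-8-hydroxy-10-(4-hydroxy-2-methylphenyl)-4,8-dimethyldec-4-en-9-ynal | O=CCC/C(C)=C/CC[C@@](C)(O)C#Cc1ccc(O)cc1C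
F7 | step 10 | (4E,8R,9Z)-8-hydroxy-10-(4-hydroxy-2-methylphenyl)-4,8-dimethyldeca-4,9-dienal | O=CCC/C(C)=C/CC[C@@](C)(O)/C=C\c1ccc(O)cc1C
F8 | step 10 | (4E)-7-[(2R)-2,6-dimethyl-8-oxo-1-oxaspiro[4.5]deca-3,6,9-trien-2-yl]-4-methylhept-4-enal | O=CCC/C(C)=C/CC[C@]1(C)C=CC2(O1)C=CC(=O)C=C2C
F9 | step 10 | (4E)-7-[(2R)-6-hydroxy-2,8-dimethyl-2H-chromen-2-yl]-4-methylhept-4-enal | O=CCC/C(C)=C/CC[C@]1(C)C=Cc2cc(O)cc(C)c2O1
F10 | step 12 | (2Z,6E,10R,11Z)-10-hydroxy-12-(4-hydroxy-2-methylphenyl)-6,10-dimethyl-2-(4-methylpent-3-en-1-yl)dodeca-2,6,11-trienoic acid | CC(C)=CCC/C(=C/CC/C(C)=C/CC[C@@](C)(O)/C=C\c1ccc(O)cc1C)C(=O)O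
F11 | step 12 | (2Z,6E)-9-[(2R)-2,6-dimethyl-8-oxo-1-oxaspiro[4.5]deca-3,6,9-trien-2-yl]-6-methyl-2-(4-methylpent-3-en-1-yl)nona-2,6-dienoic acid | CC(C)=CCC/C(=C/CC/C(C)=C/CC[C@]1(C)C=CC2(O1)C=CC(=O)C=C2C)C(=O)O
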